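## The problem

Phylloflavan 15 is the ester formed between O3 of (+)-catechin, (2R,3S), and (3S)-5-(3,4-dihydroxyphenyl)-3-hydroxypentanoic acid. Its only rings are the chroman (rings A and C) and two catechol rings, so with the flavan taken from nature no ring has to be built, and the task is to assemble a five-carbon acyl chain on a hindered secondary oxygen. Flavan C2 and C3 arrive as a trans pair with the flavan, but the chain carbinol C3 is separated from them by O3, C1 and C2, cannot be controlled by them, and so has to come from a reagent or the chiral pool and be carried through untouched. Six phenolic hydroxyls are present, four in two oxidation-prone catechols and two on the phloroglucinol-type ring A, which is nucleophilic at C6 and C8; they must stay masked until a final neutral, reductive release. The C2–O1 bond of ring C is benzylic and para to an oxygen of ring B, so it ionises under acid (epimerisation at flavan C2) and can be cut by forcing hydrogenolysis. The acyl part is a β-hydroxy ester, open to dehydration and to retro-aldol cleavage under base, and the parent β-hydroxy acid is a poor acyl donor for the shielded O3 unless its carbinol is protected first. The enabling feature is that the ester carbonyl C1 lies between O3 and the chain C2 methylene, which is next to the carbinol C3: C1 can be fixed to O3 first as a simple carbonic acid derivative and the C1–C2 bond then made by a C2 carbanion, provided a removable acidifying group on C2 lets that carbanion exist beside the C3 alkoxide.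

## Retrosynthesis

**15 from 14.** The six aryl O–benzyl bonds are cut last. Benzyl ethers survive organolithium reagents and single-electron reductants and fall together under neutral hydrogenolysis; methyl ethers would need Lewis acids that endanger C2–O1, and acyl groups would not survive a carbanion. Hexa-O-benzylphylloflavan 14 has the same skeleton as 15 but is stable to air and chromatography. The forward step must spare the C2–O1 bond and the ester.

**14 from 13.** A phenylsulfonyl group is placed on chain C2, so the forward reaction cuts a C–S bond. An unstabilised C2 carbanion next to an oxygen-bearing C3 cannot be used, whereas a sulfonyl carbanion tolerates a neighbouring alkoxide, and the sulfonyl group is removed reductively without touching benzyl ethers. The sulfonyl ester 13 carries one stereorandom centre that is erased on the way to 14. The forward step must cleave C–S without expelling the β-hydroxyl.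

**13 from 4 and 11 (through 12).** The chain C1–C2 bond is cut. The neighbouring cut at O3–C1 is the obvious esterification, but it would need a free β-hydroxy acid to be made, protected, activated and forced onto a hindered alcohol, with elimination as a side reaction. The cut at C2–C3, an acetate-type aldol on O3, gives no control over the carbinol. Cutting C1–C2 leaves the carbonyl on O3 as the imidazole carboxylate 4 and the rest of the chain as the (S)-β-hydroxy sulfone 11, two fragments of similar size whose stereocentres are complete. The forward reaction needs the dianion 12 to acylate at carbon and not at oxygen, and the acidic product 13 has to be kept as its anion until quench.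

**4 from 2 and 3; 2 from 1.** The O3–carbonyl bond is cut to tetra-O-benzylcatechin 2 and 1,1'-carbonyldiimidazole 3, and the four phenolic benzyl ethers are cut to (+)-catechin 1. This supplies ring C with both stereocentres at no cost. The forward steps need the phenols of 1 to react before the aliphatic hydroxyl, then clean mono-acylation of 2 by 3.

**11 from 10.** The C–S bond at the primary carbon is cut, which leads back to the (S)-chlorohydrin 10. A primary chloride next to the carbinol is displaced without any bond to the stereocentre being broken, so 11 inherits the configuration of 10. The forward step needs alkylation of the ambident sulfur nucleophile at sulfur and not at oxygen.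

**10 from 7 and 8 (through 9); 7 from 6 from 5.** The chain C4–C5 bond is cut to the benzylic Grignard reagent 9 and (S)-epichlorohydrin 8. Compound 8 supplies chain C2, C3 and C4 with the carbinol configuration already correct, which no neighbouring cut offers. The forward reaction must open the epoxide at its CH2 terminus only. The chloride 7 follows from the alcohol 6 and from 3,4-bis(benzyloxy)benzaldehyde 5 by reduction and chlorination.

## Roads not taken

Alternative 1: The cut is the O1–C2 bond of ring C, with the O3 ester seen as the remnant of a cyclic orthoester. In the forward key step BF3·OEt2 would ionise the 2-methoxy-1,3-dioxolane A2 at its orthoester carbon. The free C8a phenol oxygen would then displace the ring oxygen at flavan C2 with inversion, closing ring C and leaving the acyl group on O3, so that the product is hepta-O-benzylphylloflavan A1. The merits are that ring closure and ester formation happen in one operation, no hindered alcohol is acylated and no strong base is used. It is also the only plan here that does not depend on natural catechin, so analogues of A1 in the enantiomeric or modified flavan series would be reached equally well. The weak points are several. Ring C and both its stereocentres are rebuilt by asymmetric dihydroxylation although 1 supplies them. The chain fragment of A2 must still be made enantiopure, benzylated at its carbinol and raised to the orthoester oxidation level. The benzylic carbon carrying the 3,4-dialkoxyphenyl ring ionises easily, so an SN1 component would erode flavan C2 of A1. The cation from A2 can also be opened at its other carbon or trapped at its central carbon. In comparison this road is clearly longer and carries more stereochemical risk; the chosen plan sets a two-step preparation of 4 from 1 against the independence from the chiral pool that this road offers.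

Alternative 2: The cut is the chain C4–C5 bond, drawn as a double bond. In the forward key step the second-generation Grubbs catalyst RuCl2(PCy3)(H2IMes)(CHPh) would join the terminal alkene of tetra-O-benzylcatechin 3-O-[(3R)-3-hydroxypent-4-enoate] A4 to 3,4-bis(benzyloxy)styrene A5, giving the (E)-alkene A3. The new double bond of A3 would be saturated in the same hydrogenation that removes the benzyl groups. The merits are real: the carbon–carbon bond is made catalytically under neutral conditions, no auxiliary group is introduced and removed, no organolithium is needed, and the alkene reduction costs no step. In these respects this road is better than the chosen plan. Its weak points are that A4 still has to be made by joining a β-hydroxy acyl donor with a separately set allylic carbinol to O3, so the esterification problem is moved, not solved. Secondary allylic alcohols such as A4 can isomerise to ketones under ruthenium alkylidene catalysis, and A5 homodimerises readily. In A3 the carbinol is allylic to a styrene, so the final palladium step could hydrogenolyse its C–O bond or isomerise it to the ketone. In comparison, the chosen plan never makes the O3 ester from a β-hydroxy acid and its carbinol is never allylic; it pays for this with a stoichiometric sulfonyl group and two extra reagents, n-BuLi and SmI2.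

Alternative 3: The cut is the chain C3–O bond, made by way of a C3–B bond. In the forward key step a copper boryl complex from CuCl, NaOtBu, a chiral ferrocenyl bisphosphine and B2pin2 would add to the (E)-enoate A7 in the presence of methanol, giving the (3S)-pinacolboryl ester A6. Oxidation of A6 with retention would then give the carbinol. The merits are that A7 comes from 2 and the robust unsaturated acid A8 by ordinary esterification, and that the stereocentre of A6 is set catalytically, with either configuration available by choice of ligand. The overall step count is at least as short as that of the chosen plan, and no stoichiometric activating group is needed. The weak points are that the chain stereocentre is created on a substrate, A7, that already carries two remote stereocentres, so any shortfall in selectivity appears in A6 as a diastereomer that differs only at a distant carbon and would be hard to remove. The alkoxide and methanol of the borylation, and the basic peroxide of the oxidation, also act on a hindered but cleavable ester and on a newly formed β-hydroxy ester. In comparison this road matches or beats the chosen one in economy. The chosen plan sets against it a carbinol of full enantiopurity from 8, carried through without any bond to it being broken, so that no stereochemical purification is needed at any stage.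

Key step: step 7

Assumption: the chain is numbered from the ester carbonyl C1 to the benzylic CH2 C5 and the flavan keeps its usual numbering; read from the structure, the flavan unit is that of (+)-catechin, (2R,3S), and the chain carbinol is (S).

## Route

Step 1
Reactants: 1 (+)-catechin
Product: 2 (2R,3S)-5,7-bis(benzyloxy)-2-[3,4-bis(benzyloxy)phenyl]chroman-3-ol (tetra-O-benzylcatechin)
Conditions: BnBr (4.2 equiv), K2CO3, DMF, 0 °C → rt, argon
Reagents that add atoms: benzyl bromide, BrCc1ccccc1
Why: Williamson etherification: K2CO3 deprotonates the four phenols but not the aliphatic 3-hydroxyl, so O3 stays free; low temperature and exclusion of air limit C-benzylation of ring A and base-induced epimerisation at flavan C2, and no stereocentre is touched.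

Step 2
Reactants: 2 tetra-O-benzylcatechin; 3 1,1'-carbonyldiimidazole
Product: 4 (2R,3S)-5,7-bis(benzyloxy)-2-[3,4-bis(benzyloxy)phenyl]chroman-3-yl 1H-imidazole-1-carboxylate
Conditions: 3 (1.5 equiv), CH2Cl2, rt; aqueous wash, short chromatography
Reagents that add atoms: none
Why: Acyl transfer from 3 to the secondary alcohol gives the alkyl imidazole-1-carboxylate; the excess of 3 suppresses the symmetrical carbonate, and the C3–O bond is not broken, so the (2R,3S) configuration is retained.

Step 3
Reactants: 5 3,4-bis(benzyloxy)benzaldehyde
Product: 6 [3,4-bis(benzyloxy)phenyl]methanol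
Conditions: NaBH4, THF/MeOH, 0 °C
Reagents that add atoms: none
Why: Hydride reduction of an aromatic aldehyde; the benzyl ethers are inert.

Step 4
Reactants: 6 [3,4-bis(benzyloxy)phenyl]methanol
Product: 7 1,2-bis(benzyloxy)-4-(chloromethyl)benzene
Conditions: SOCl2 (1.2 equiv), CH2Cl2, 0 °C → rt
Reagents that add atoms: thionyl chloride, O=S(Cl)Cl
Why: Chlorination of a benzylic alcohol through its chlorosulfite; the electron-rich benzylic chloride should be used directly, without storage.

Step 5
Reactants: 7 1,2-bis(benzyloxy)-4-(chloromethyl)benzene; 8 (S)-epichlorohydrin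
Product: 10 (2S)-4-[3,4-bis(benzyloxy)phenyl]-1-chlorobutan-2-ol, via benzylic Grignard reagent 9 (not isolated)
Conditions: Mg (excess, I2-activated), THF, 0 °C, slow addition of 7 (1.5 equiv); then CuI (10 mol%), 8 (1.0 equiv), THF, −40 → −20 °C; aq. NH4Cl at −20 °C
Reagents that add atoms: none
Why: Grignard formation followed by copper-catalysed SN2 opening of the terminal epoxide at its unsubstituted CH2, which forms chain C4–C5. The stereocentre of 8 is not attacked and becomes the (S)-carbinol unchanged; slow addition to excess Mg limits Wurtz coupling, and the cold quench keeps the magnesium chlorohydrinate from closing to a new epoxide.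

Step 6
Reactants: 10 (2S)-4-[3,4-bis(benzyloxy)phenyl]-1-chlorobutan-2-ol
Product: 11 (2S)-4-[3,4-bis(benzyloxy)phenyl]-1-(phenylsulfonyl)butan-2-ol
Conditions: PhSO2Na (3 equiv), n-Bu4NI (10 mol%), DMF, 80 °C
Reagents that add atoms: sodium benzenesulfinate, [Na+].[O-]S(=O)c1ccccc1
Why: SN2 S-alkylation of the ambident sulfinate at the primary carbon with iodide catalysis. Whether chloride leaves directly or through a transient epoxide reopened at its CH2, no bond to the carbinol carbon is broken, so the (S) configuration is retained.

Step 7
Reactants: 11 (2S)-4-[3,4-bis(benzyloxy)phenyl]-1-(phenylsulfonyl)butan-2-ol; 4 tetra-O-benzylcatechin 3-O-(imidazole-1-carboxylate)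
Product: 13 (2R,3S)-5,7-bis(benzyloxy)-2-[3,4-bis(benzyloxy)phenyl]chroman-3-yl (3S)-5-[3,4-bis(benzyloxy)phenyl]-3-hydroxy-2-(phenylsulfonyl)pentanoate (both C2 epimers), via dilithio dianion 12 (not isolated)
Conditions: 11 (2.0 equiv), n-BuLi (4.0 equiv), THF, −78 → −20 °C; then 4 (1.0 equiv), THF, −78 °C; AcOH, −78 °C
Reagents that add atoms: none
Why: C-Acylation of an α-sulfonyl carbanion (Claisen-type alkoxycarbonylation); the closest known reaction type is the carboxylation of sulfone carbanions and of β-hydroxy sulfone dianions with chloroformates, carbonates and acyl imidazoles. The first equivalent of n-BuLi forms the lithium alkoxide of 11 and the second removes an α-sulfonyl proton to give 12; the carbanion adds to the carbonyl of 4 and the tetrahedral adduct expels lithium imidazolide, a far better leaving group than the flavanyl alkoxide, so chain C1–C2 forms with the O3–C1 bond intact. No ring closes and no stereocentre of the target is created: chain C2 arises as a mixture of epimers that step 8 erases, while chain C3 (from 8) and flavan C2 and C3 (from 1) have no bond broken. The selectivity needed is carbon over oxygen acylation, secured by the much higher nucleophilicity of the sulfonyl carbanion than of the aggregated lithium alkoxide at −78 °C and by quenching cold before the alkoxide can react. Because 13 is a stronger carbon acid than 11, about two equivalents of 12 are used per 4: the second acts as base, the product rests as its alkoxide enolate, which can undergo neither retro-aldol cleavage nor β-elimination, and the protonated half returns as 11 on chromatography. The alkoxide of 12 likewise guards the carbinol of the nucleophile against elimination, and the benzyl ethers are inert to the base.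

Step 8
Reactants: 13 hexa-O-benzyl-2-(phenylsulfonyl)phylloflavan (C2 epimers)
Product: 14 (2R,3S)-5,7-bis(benzyloxy)-2-[3,4-bis(benzyloxy)phenyl]chroman-3-yl (3S)-5-[3,4-bis(benzyloxy)phenyl]-3-hydroxypentanoate (hexa-O-benzylphylloflavan)
Conditions: SmI2 (3 equiv), THF/MeOH, −78 → −40 °C
Reagents that add atoms: none
Why: Reductive desulfonylation of an α-sulfonyl ester by single-electron transfer from divalent samarium: C–S cleavage gives sulfinate and a samarium enolate, which MeOH protonates at low temperature before the β-hydroxyl can leave, as in the SmI2 reduction of α-heterosubstituted carbonyl compounds and of α,β-epoxy ketones to β-hydroxy carbonyl compounds. The stereorandom chain C2 becomes CH2; benzyl ethers and the ester are not reduced.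

Step 9
Reactants: 14 hexa-O-benzylphylloflavan
Product: 15 phylloflavan, (2R,3S)-2-(3,4-dihydroxyphenyl)-5,7-dihydroxychroman-3-yl (3S)-5-(3,4-dihydroxyphenyl)-3-hydroxypentanoate
Conditions: H2 (1 atm), Pd(OH)2/C, THF/MeOH, rt; filtration and concentration under argon
Reagents that add atoms: none
Why: Catalytic hydrogenolysis of the six aryl benzyl ethers under neutral conditions; Pd(OH)2/C at ambient pressure is the usual catalyst for benzylated flavan-3-ols and should leave the C2–O1 bond, the ester and all three stereocentres intact, and handling under argon protects the free catechols.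

## Compound list

1 | (+)-catechin, (2R,3S)-2-(3,4-dihydroxyphenyl)chroman-3,5,7-triol | O[C@H]1Cc2c(O)cc(O)cc2O[C@@H]1c1ccc(O)c(O)c1 | starting material
2 | (2R,3S)-5,7-bis(benzyloxy)-2-[3,4-bis(benzyloxy)phenyl]chroman-3-ol | O[C@H]1Cc2c(OCc3ccccc3)cc(OCc3ccccc3)cc2O[C@@H]1c1ccc(OCc2ccccc2)c(OCc2ccccc2)c1 | intermediate
3 | 1,1'-carbonyldiimidazole | O=C(n1ccnc1)n1ccnc1 | starting material
4 | (2R,3S)-5,7-bis(benzyloxy)-2-[3,4-bis(benzyloxy)phenyl]chroman-3-yl 1H-imidazole-1-carboxylate | O=C(n1ccnc1)O[C@H]1Cc2c(OCc3ccccc3)cc(OCc3ccccc3)cc2O[C@@H]1c1ccc(OCc2ccccc2)c(OCc2ccccc2)c1 | intermediate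
5 | 3,4-bis(benzyloxy)benzaldehyde | O=Cc1ccc(OCc2ccccc2)c(OCc2ccccc2)c1 | starting material
6 | [3,4-bis(benzyloxy)phenyl]methanol | OCc1ccc(OCc2ccccc2)c(OCc2ccccc2)c1 | intermediate
7 | 1,2-bis(benzyloxy)-4-(chloromethyl)benzene | ClCc1ccc(OCc2ccccc2)c(OCc2ccccc2)c1 | intermediate
8 | (S)-epichlorohydrin, (2S)-2-(chloromethyl)oxirane | ClC[C@@H]1CO1 | starting material
9 | [3,4-bis(benzyloxy)benzyl]magnesium chloride, formed in the flask | Cl[Mg]Cc1ccc(OCc2ccccc2)c(OCc2ccccc2)c1 | intermediate
10 | (2S)-4-[3,4-bis(benzyloxy)phenyl]-1-chlorobutan-2-ol | ClC[C@@H](O)CCc1ccc(OCc2ccccc2)c(OCc2ccccc2)c1 | intermediate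
11 | (2S)-4-[3,4-bis(benzyloxy)phenyl]-1-(phenylsulfonyl)butan-2-ol | O=S(=O)(C[C@@H](O)CCc1ccc(OCc2ccccc2)c(OCc2ccccc2)c1)c1ccccc1 | intermediate
12 | dilithio dianion of 11 (lithium alkoxide, α-lithio sulfone), formed in the flask | O=S(=O)(C([Li])[C@@H](O[Li])CCc1ccc(OCc2ccccc2)c(OCc2ccccc2)c1)c1ccccc1 | intermediate
13 | (2R,3S)-5,7-bis(benzyloxy)-2-[3,4-bis(benzyloxy)phenyl]chroman-3-yl (3S)-5-[3,4-bis(benzyloxy)phenyl]-3-hydroxy-2-(phenylsulfonyl)pentanoate, C2 epimers | O=C(C([C@@H](O)CCc1ccc(OCc2ccccc2)c(OCc2ccccc2)c1)S(=O)(=O)c1ccccc1)O[C@H]1Cc2c(OCc3ccccc3)cc(OCc3ccccc3)cc2O[C@@H]1c1ccc(OCc2ccccc2)c(OCc2ccccc2)c1 | intermediate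
14 | (2R,3S)-5,7-bis(benzyloxy)-2-[3,4-bis(benzyloxy)phenyl]chroman-3-yl (3S)-5-[3,4-bis(benzyloxy)phenyl]-3-hydroxypentanoate | O=C(C[C@@H](O)CCc1ccc(OCc2ccccc2)c(OCc2ccccc2)c1)O[C@H]1Cc2c(OCc3ccccc3)cc(OCc3ccccc3)cc2O[C@@H]1c1ccc(OCc2ccccc2)c(OCc2ccccc2)c1 | intermediate
15 | phylloflavan | O=C(C[C@@H](O)CCc1ccc(O)c(O)c1)O[C@H]1Cc2c(O)cc(O)cc2O[C@@H]1c1ccc(O)c(O)c1 | target

## Step count and risks

Total step count: 9. Longest linear sequence: 7 steps (steps 3 to 9, from 5 to 15); the catechin branch (steps 1 and 2) joins at step 7.

**Step 7 (key step).** What may go wrong: proton transfer from the newly formed, more acidic sulfonyl ester to unreacted carbanion, which stops the acylation short. On warming, the lithium alkoxide may acylate at oxygen, or base-induced elimination may occur across flavan C3–C4 or C2–C3 of the carbonyl-imidazole. Retro-aldol cleavage is possible if the quench is not cold and acidic. Fallback: it sets out from 2 and 7 and returns at 14, which also makes step 8 unnecessary. Heating 2 with 2,2,6-trimethyl-4H-1,3-dioxin-4-one in toluene (acylketene trapping) should give tetra-O-benzylcatechin 3-O-acetoacetate F1. Its dianion (NaH, then n-BuLi, THF, 0 °C) should be alkylated at the terminal carbon by 7 to give tetra-O-benzylcatechin 3-O-[5-(3,4-bis(benzyloxy)phenyl)-3-oxopentanoate] F2. Noyori hydrogenation of this keto ester with RuCl2[(S)-BINAP] and H2 should then set the (3S)-carbinol by catalyst control and give 14. The sense is assigned by analogy with simple 3-oxoalkanoates and would be confirmed by comparison with material from the main route.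

**Step 5.** What may go wrong: Wurtz homocoupling while the Grignard reagent forms from the electron-rich benzylic chloride, and closure of the magnesium chlorohydrinate to an epoxide followed by a second addition. Fallback: it sets out from 7 and returns at 11, bypassing 10 and step 6. The dianion of 1-(phenylsulfonyl)propan-2-one (NaH, then n-BuLi) should be alkylated at its methyl carbon by 7 to give 4-[3,4-bis(benzyloxy)phenyl]-1-(phenylsulfonyl)butan-2-one F3. Asymmetric hydrogenation of this β-keto sulfone with RuCl2[(S)-BINAP] and H2 should give 11. The (S) sense is expected by analogy with β-keto esters and would be checked on a Mosher ester.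

**Step 6.** What may go wrong: sluggish displacement at a primary chloride flanked by an oxygenated carbon, and O-alkylation of the ambident sulfinate. Fallback: it sets out from 10 and returns at 11. The far more nucleophilic thiolate (PhSH, K2CO3, DMF) should give (2S)-4-[3,4-bis(benzyloxy)phenyl]-1-(phenylsulfanyl)butan-2-ol F4. Oxidation of this sulfide with H2O2 and catalytic (NH4)6Mo7O24 in EtOH should then give 11.

**Step 8.** What may go wrong: expulsion of the β-hydroxyl from the samarium enolate (dehydration to the enoate) in competition with protonation, and retro-aldol fragmentation of the β-hydroxy sulfonyl ester under the methoxide that forms. Fallback: it sets out from 13 and returns at 14. Silylation (TESOTf, 2,6-lutidine, CH2Cl2, −78 °C) should give the 3-O-triethylsilyl ether of 13 F5, in which the oxygen can neither bind samarium as a leaving group nor start a retro-aldol. SmI2 in THF/MeOH should then give the 3-O-triethylsilyl ether of 14 F6, and HF·pyridine in THF at 0 °C should release 14.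

**Step 9.** What may go wrong: reductive opening of ring C at the benzylic C2–O1 bond on prolonged exposure, incomplete removal of all six groups, and air oxidation of the catechols during isolation. Fallback: it sets out from 14 and returns at 15 without any new intermediate. The benzyl groups would be removed by Lewis acid instead of hydrogen, with BCl3 and pentamethylbenzene as cation scavenger in CH2Cl2 at −78 °C. The temperature is kept low because the same C2–O1 bond can ionise under Lewis acid.

## Further compounds

F1 | step 7 | tetra-O-benzylcatechin 3-O-acetoacetate | CC(=O)CC(=O)O[C@H]1Cc2c(OCc3ccccc3)cc(OCc3ccccc3)cc2O[C@@H]1c1ccc(OCc2ccccc2)c(OCc2ccccc2)c1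
F2 | step 7 | tetra-O-benzylcatechin 3-O-[5-(3,4-bis(benzyloxy)phenyl)-3-oxopentanoate] | O=C(CC(=O)CCc1ccc(OCc2ccccc2)c(OCc2ccccc2)c1)O[C@H]1Cc2c(OCc3ccccc3)cc(OCc3ccccc3)cc2O[C@@H]1c1ccc(OCc2ccccc2)c(OCc2ccccc2)c1
F3 | step 5 | 4-[3,4-bis(benzyloxy)phenyl]-1-(phenylsulfonyl)butan-2-one | O=C(CCc1ccc(OCc2ccccc2)c(OCc2ccccc2)c1)CS(=O)(=O)c1ccccc1
F4 | step 6 | (2S)-4-[3,4-bis(benzyloxy)phenyl]-1-(phenylsulfanyl)butan-2-ol | c1ccccc1SC[C@@H](O)CCc1ccc(OCc2ccccc2)c(OCc2ccccc2)c1
F5 | step 8 | 3-O-triethylsilyl ether of 13 (C2 epimers) | O=C(C([C@@H](O[Si](CC)(CC)CC)CCc1ccc(OCc2ccccc2)c(OCc2ccccc2)c1)S(=O)(=O)c1ccccc1)O[C@H]1Cc2c(OCc3ccccc3)cc(OCc3ccccc3)cc2O[C@@H]1c1ccc(OCc2ccccc2)c(OCc2ccccc2)c1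
F6 | step 8 | 3-O-triethylsilyl ether of 14 | O=C(C[C@@H](O[Si](CC)(CC)CC)CCc1ccc(OCc2ccccc2)c(OCc2ccccc2)c1)O[C@H]1Cc2c(OCc3ccccc3)cc(OCc3ccccc3)cc2O[C@@H]1c1ccc(OCc2ccccc2)c(OCc2ccccc2)c1
F0 | step 9 | none | none
A1 | alternative 1 | hepta-O-benzylphylloflavan | O=C(C[C@@H](OCc1ccccc1)CCc1ccc(OCc2ccccc2)c(OCc2ccccc2)c1)O[C@H]1Cc2c(OCc3ccccc3)cc(OCc3ccccc3)cc2O[C@@H]1c1ccc(OCc2ccccc2)c(OCc2ccccc2)c1
A2 | alternative 1 | cyclic methyl orthoester (2-methoxy-1,3-dioxolane) of (1S,2S)-3-[2,4-bis(benzyloxy)-6-hydroxyphenyl]-1-[3,4-bis(benzyloxy)phenyl]propane-1,2-diol carrying the (2S)-2-(benzyloxy)-4-[3,4-bis(benzyloxy)phenyl]butyl group at the orthoester carbon | COC1(C[C@@H](OCc2ccccc2)CCc2ccc(OCc3ccccc3)c(OCc3ccccc3)c2)O[C@@H](Cc2c(O)cc(OCc3ccccc3)cc2OCc2ccccc2)[C@H](c2ccc(OCc3ccccc3)c(OCc3ccccc3)c2)O1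
A3 | alternative 2 | tetra-O-benzylcatechin 3-O-[(3R,4E)-5-(3,4-bis(benzyloxy)phenyl)-3-hydroxypent-4-enoate] | O=C(C[C@@H](O)/C=C/c1ccc(OCc2ccccc2)c(OCc2ccccc2)c1)O[C@H]1Cc2c(OCc3ccccc3)cc(OCc3ccccc3)cc2O[C@@H]1c1ccc(OCc2ccccc2)c(OCc2ccccc2)c1
A4 | alternative 2 | tetra-O-benzylcatechin 3-O-[(3R)-3-hydroxypent-4-enoate] | O=C(C[C@@H](O)C=C)O[C@H]1Cc2c(OCc3ccccc3)cc(OCc3ccccc3)cc2O[C@@H]1c1ccc(OCc2ccccc2)c(OCc2ccccc2)c1
A5 | alternative 2 | 3,4-bis(benzyloxy)styrene | C=Cc1ccc(OCc2ccccc2)c(OCc2ccccc2)c1
A6 | alternative 3 | tetra-O-benzylcatechin 3-O-[(3S)-5-(3,4-bis(benzyloxy)phenyl)-3-(4,4,5,5-tetramethyl-1,3,2-dioxaborolan-2-yl)pentanoate] | O=C(C[C@@H](B1OC(C)(C)C(C)(C)O1)CCc1ccc(OCc2ccccc2)c(OCc2ccccc2)c1)O[C@H]1Cc2c(OCc3ccccc3)cc(OCc3ccccc3)cc2O[C@@H]1c1ccc(OCc2ccccc2)c(OCc2ccccc2)c1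
A7 | alternative 3 | tetra-O-benzylcatechin 3-O-[(2E)-5-(3,4-bis(benzyloxy)phenyl)pent-2-enoate] | O=C(/C=C/CCc1ccc(OCc2ccccc2)c(OCc2ccccc2)c1)O[C@H]1Cc2c(OCc3ccccc3)cc(OCc3ccccc3)cc2O[C@@H]1c1ccc(OCc2ccccc2)c(OCc2ccccc2)c1
A8 | alternative 3 | (2E)-5-[3,4-bis(benzyloxy)phenyl]pent-2-enoic acid | O=C(O)/C=C/CCc1ccc(OCc2ccccc2)c(OCc2ccccc2)c1
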